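**Retrosynthetic overview**
- Perlatolic acid (16) comes from its benzyl ester and benzyl ether 15 by a final hydrogenolysis.
- The route rests on the substitution of ring B. C1 (carboxyl) and C6 (pentyl) are adjacent and map onto C2 and C3 of an oct-2-ynoate. C2–C3–C4–C5 carry oxygen at C2 and C4 and map onto a 1,1,3-trioxygenated butadiene whose C4 oxygen already bears the ring A acyl group.
- Ring B of 15 is therefore opened at C1–C2 and C5–C6 into diene 10 and benzyl oct-2-ynoate 12 ([4+2] cycloaddition, then loss of methanol).
- Diene 10 comes from enol ester 9 (γ-deprotonation, O-silylation), and 9 from O-acylation of methyl acetoacetate with the ring A acid chloride. Ring A acid 6 comes from olivetol by formylation, 4-O-methylation, 2-O-benzylation and oxidation.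
- Ring order: ring A is bought with olivetol; ring B is the only ring formed (step 8).

Key step: step 8

Assumption: the ketene acetal C=C geometry of diene 10 and the configuration of the transient ketal carbon of adduct 13 are left unassigned, since both are erased on aromatisation; the target has no stereocentre.

**Route**

Step 1
Reactants: 1 olivetol
Product: 3 2,4-dihydroxy-6-pentylbenzaldehyde, via iminium chloride 2 (not isolated)
Conditions: POCl3, DMF, 0 °C to rt; then H2O, 50 °C
Reagents that add atoms: N,N-dimethylformamide CN(C)C=O (formyl carbon); water O (carbonyl oxygen)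
Why: Vilsmeier–Haack formylation, in which the chloroiminium ion should attack the ring position para to one hydroxyl and ortho to the other rather than the more crowded position between the two hydroxyls, and water then hydrolyses iminium salt 2 to the aldehyde.

Step 2
Reactants: 3 2,4-dihydroxy-6-pentylbenzaldehyde
Product: 4 2-hydroxy-4-methoxy-6-pentylbenzaldehyde
Conditions: MeI (1.05 equiv), K2CO3, acetone, rt
Reagents that add atoms: iodomethane CI
Why: Williamson ether synthesis, selective for the 4-OH because the 2-OH is tied up in a hydrogen bond to the formyl oxygen and is both less acidic and less accessible.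

Step 3
Reactants: 4 2-hydroxy-4-methoxy-6-pentylbenzaldehyde
Product: 5 2-(benzyloxy)-4-methoxy-6-pentylbenzaldehyde
Conditions: BnBr, K2CO3, DMF, 60 °C
Reagents that add atoms: benzyl bromide BrCc1ccccc1
Why: Williamson etherification of the remaining chelated phenol under more forcing conditions, with benzyl chosen so that it leaves together with the benzyl ester in the last step.

Step 4
Reactants: 5 2-(benzyloxy)-4-methoxy-6-pentylbenzaldehyde
Product: 6 2-(benzyloxy)-4-methoxy-6-pentylbenzoic acid
Conditions: NaClO2, NaH2PO4, 2-methylbut-2-ene, t-BuOH/H2O, rt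
Reagents that add atoms: sodium chlorite [Na+].[O-]Cl=O
Why: Pinnick oxidation, in which chlorous acid converts the hindered aldehyde to the acid without touching the benzyl ether, while the alkene scavenges the hypochlorous acid that would otherwise chlorinate the electron-rich ring.

Step 5
Reactants: 6 2-(benzyloxy)-4-methoxy-6-pentylbenzoic acid; 7 methyl acetoacetate
Product: 9 methyl (E)-3-{[2-(benzyloxy)-4-methoxy-6-pentylbenzoyl]oxy}but-2-enoate, via acid chloride 8 (not isolated)
Conditions: (COCl)2, DMF (cat.), CH2Cl2, 0 °C to rt, evaporate; then 7, Et3N, DMPU, 0 °C to rt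
Reagents that add atoms: none
Why: Acid chloride formation followed by O-acylation of a β-keto ester enolate (enol ester formation); the ammonium enolate in a dipolar aprotic medium should react at oxygen, the crowded acyl chloride disfavours C-acylation further, and the non-chelated enolate should lead mainly to the E-isomer, in which the methyl group lies cis to the ester as step 6 requires.

Step 6
Reactants: 9 methyl (E)-3-{[2-(benzyloxy)-4-methoxy-6-pentylbenzoyl]oxy}but-2-enoate
Product: 10 4-methoxy-4-(trimethylsilyloxy)buta-1,3-dien-2-yl 2-(benzyloxy)-4-methoxy-6-pentylbenzoate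
Conditions: Me3SiCl, then LiN(i-Pr)2 (1.1 equiv), THF, −78 °C; non-aqueous work-up (pentane, filtration), used crude
Reagents that add atoms: chlorotrimethylsilane C[Si](C)(C)Cl
Why: Vinylketene silyl acetal formation by kinetic γ-deprotonation of a 3-oxy-but-2-enoate and O-silylation of the extended dienolate, as practised for the 3-methoxy and 3-silyloxy analogues; the 2,6-disubstituted benzoyl carbonyl is shielded from the bulky amide, and the silyl chloride present from the start should trap the dienolate before it can fragment.

Step 7
Reactants: 11 oct-2-ynoic acid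
Product: 12 benzyl oct-2-ynoate
Conditions: BnBr, KHCO3, DMF, rt
Reagents that add atoms: benzyl bromide BrCc1ccccc1
Why: Ester formation by SN2 alkylation of the carboxylate, with a base too weak to add to or isomerise the conjugated alkyne.

Step 8
Reactants: 10 4-methoxy-4-(trimethylsilyloxy)buta-1,3-dien-2-yl 2-(benzyloxy)-4-methoxy-6-pentylbenzoate; 12 benzyl oct-2-ynoate
Product: 15 benzyl 4-{[2-(benzyloxy)-4-methoxy-6-pentylbenzoyl]oxy}-2-hydroxy-6-pentylbenzoate (benzyl 2'-O-benzylperlatolate), via cycloadduct 13 (not isolated), via aryl silyl ether 14 (not isolated)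
Conditions: 12 (3 equiv), xylene (concentrated), 140 °C, sealed tube, Ar; then 1 M HCl, THF, rt
Reagents that add atoms: none
Why: This is a thermal, asynchronous [4+2] cycloaddition (Diels–Alder benzannulation) in which the CH2 terminus C1 of the diene, made the most nucleophilic carbon by the ketene acetal oxygens at C4 and the aroyloxy oxygen at C2, bonds first to the pentyl-bearing C3 of the ynoate, after which the ketene acetal carbon C4 closes onto ynoate C2. The closest known reaction type is the benzannulation of 1,1-dialkoxy-3-silyloxybutadienes and 1-alkoxy-1,3-bis(silyloxy)butadienes with alk-2-ynoates to give 6-alkylresorcylates, and 2-acyloxybutadienes are established Diels–Alder dienes, so the aroyloxy group should slow the reaction without changing its course. Ring B is closed in this single bimolecular cycloaddition on the s-cis diene, forming the ring B bonds C5–C6 and C1–C2 without a tether; adduct 13 then loses methanol by 1,4-elimination between the ketal carbon and the doubly allylic CH2 to give aryl silyl ether 14, whose O–Si bond is cleaved by dilute acid. No stereocentre is created in the product, since the ketal carbon of 13 forms as a racemate and becomes the sp2 carbon C2 of the arene. The step needs the regiochemistry that places the benzyl ester between the hydroxyl and the pentyl group and the aroyloxy group para to the ester, and the match between the push–pull polarisation of the diene and that of the conjugated ester secures it. It also needs the enol ester to survive heating, which the 2,6-disubstitution of the ring A benzoyl group secures by blocking acyl transfer.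

Step 9
Reactants: 15 benzyl 2'-O-benzylperlatolate
Product: 16 perlatolic acid
Conditions: H2 (1 atm), 10% Pd/C, EtOAc, rt
Reagents that add atoms: none
Why: Catalytic hydrogenolysis cleaves the two benzylic C–O bonds (benzyl ether and benzyl ester) and leaves the aryl ester link, the aryl methyl ether and the phenols intact.

**Compound list**
1 | olivetol (5-pentylbenzene-1,3-diol) | CCCCCc1cc(O)cc(O)c1 | starting material
2 | N-[(2,4-dihydroxy-6-pentylphenyl)methylidene]-N-methylmethanaminium chloride | CCCCCc1cc(O)cc(O)c1C=[N+](C)C.[Cl-] | intermediate (not isolated)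
3 | 2,4-dihydroxy-6-pentylbenzaldehyde | CCCCCc1cc(O)cc(O)c1C=O | intermediate
4 | 2-hydroxy-4-methoxy-6-pentylbenzaldehyde | CCCCCc1cc(OC)cc(O)c1C=O | intermediate
5 | 2-(benzyloxy)-4-methoxy-6-pentylbenzaldehyde | CCCCCc1cc(OC)cc(OCc2ccccc2)c1C=O | intermediate
6 | 2-(benzyloxy)-4-methoxy-6-pentylbenzoic acid | CCCCCc1cc(OC)cc(OCc2ccccc2)c1C(=O)O | intermediate
7 | methyl acetoacetate | CC(=O)CC(=O)OC | starting material
8 | 2-(benzyloxy)-4-methoxy-6-pentylbenzoyl chloride | CCCCCc1cc(OC)cc(OCc2ccccc2)c1C(=O)Cl | intermediate (not isolated)
9 | methyl (E)-3-{[2-(benzyloxy)-4-methoxy-6-pentylbenzoyl]oxy}but-2-enoate | C/C(OC(=O)c1c(OCc2ccccc2)cc(OC)cc1CCCCC)=C\C(=O)OC | intermediate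
10 | 4-methoxy-4-(trimethylsilyloxy)buta-1,3-dien-2-yl 2-(benzyloxy)-4-methoxy-6-pentylbenzoate | C=C(OC(=O)c1c(OCc2ccccc2)cc(OC)cc1CCCCC)C=C(OC)O[Si](C)(C)C | intermediate
11 | oct-2-ynoic acid | CCCCCC#CC(=O)O | starting material
12 | benzyl oct-2-ynoate | CCCCCC#CC(=O)OCc1ccccc1 | intermediate
13 | benzyl 4-{[2-(benzyloxy)-4-methoxy-6-pentylbenzoyl]oxy}-6-methoxy-2-pentyl-6-(trimethylsilyloxy)cyclohexa-1,4-diene-1-carboxylate (racemic) | CCCCCC1=C(C(=O)OCc2ccccc2)C(OC)(O[Si](C)(C)C)C=C(OC(=O)c2c(OCc3ccccc3)cc(OC)cc2CCCCC)C1 | intermediate (not isolated)
14 | benzyl 4-{[2-(benzyloxy)-4-methoxy-6-pentylbenzoyl]oxy}-2-pentyl-6-(trimethylsilyloxy)benzoate | CCCCCc1cc(OC(=O)c2c(OCc3ccccc3)cc(OC)cc2CCCCC)cc(O[Si](C)(C)C)c1C(=O)OCc1ccccc1 | intermediate (not isolated)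
15 | benzyl 4-{[2-(benzyloxy)-4-methoxy-6-pentylbenzoyl]oxy}-2-hydroxy-6-pentylbenzoate (benzyl 2'-O-benzylperlatolate) | CCCCCc1cc(OC(=O)c2c(OCc3ccccc3)cc(OC)cc2CCCCC)cc(O)c1C(=O)OCc1ccccc1 | intermediate
16 | perlatolic acid (2-hydroxy-4-[(2-hydroxy-4-methoxy-6-pentylbenzoyl)oxy]-6-pentylbenzoic acid) | CCCCCc1cc(OC(=O)c2c(O)cc(OC)cc2CCCCC)cc(O)c1C(=O)O | target

**Step count**
Total: 9 steps. Longest linear sequence: 8 steps (steps 1–6, 8, 9); step 7 is a one-step branch.

**Steps most likely to fail**

1. Step 8. The cycloaddition may be too slow, because an aroyloxy group at diene C2 donates less than a silyloxy group and the ynoate carries an alkyl group on its β-carbon; thermal O-to-C silyl migration or hydrolysis of the ketene acetal could then consume the diene first. The adduct might also aromatise by losing trimethylsilanol instead of methanol, which would leave a methyl ether at C2 of ring B.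
   Fallback: ring B is taken ready-made and the ester link is formed by the classical depside condensation; the fallback sets out from olivetol 1 and acid 6 and comes back at 15. Olivetol 1 should be carboxylated with MeOMgOCO2Me in DMF at 120 °C, followed by aqueous HCl, to give olivetolic acid F1. Its carboxylate is benzylated (BnBr, KHCO3, DMF) to benzyl 2,4-dihydroxy-6-pentylbenzoate F2. Acid 6 and F2 are then condensed with (CF3CO)2O in toluene at rt through 2-(benzyloxy)-4-methoxy-6-pentylbenzoic trifluoroacetic anhydride F3. This should acylate only the 4-OH of F2, the 2-OH being hydrogen-bonded to the ester carbonyl, and give 15.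

2. Step 6. The amide base may remove a benzylic proton of the ring A pentyl group (lateral metalation ortho to the ester) instead of the γ-methyl proton, or the dienolate may expel the aroate before it is silylated.
   Fallback: the cycloaddition is run with a diene that carries silyl in place of the aroyl group, and ring A is attached afterwards; the fallback sets out from 12 and 6 and comes back at 15. Purchased 1-methoxy-1,3-bis(trimethylsilyloxy)buta-1,3-diene is heated with 12 (neat, 130 °C). The cycloadduct benzyl 6-methoxy-2-pentyl-4,6-bis(trimethylsilyloxy)cyclohexa-1,4-diene-1-carboxylate F4 should lose methanol to give benzyl 2-pentyl-4,6-bis(trimethylsilyloxy)benzoate F5, and dilute acid should then give benzyl 2,4-dihydroxy-6-pentylbenzoate F2. F2 is joined to 6 with (CF3CO)2O in toluene through the mixed anhydride F3, as in the first fallback, to give 15.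

3. Step 5. C-acylation of the enolate, slow acyl transfer from the crowded acid chloride, or formation of the Z-enol ester, whose methyl group is badly placed for γ-deprotonation, may erode the supply of 9.
   Fallback: the hindered acid is used as the oxygen nucleophile instead of as the acyl donor; the fallback sets out from 6 and comes back at 9. Acid 6 is added to purchased methyl buta-2,3-dienoate under amine catalysis (DABCO, MeCN, rt). This is an oxa-Michael addition of the carboxylate to the central allene carbon, and protonation of the resulting dienolate into conjugation should give 9 without any attack on the crowded carbonyl.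

**Further compounds**
F1 | step 8 | olivetolic acid (2,4-dihydroxy-6-pentylbenzoic acid) | CCCCCc1cc(O)cc(O)c1C(=O)O
F2 | step 8 | benzyl 2,4-dihydroxy-6-pentylbenzoate | CCCCCc1cc(O)cc(O)c1C(=O)OCc1ccccc1
F3 | step 8 | 2-(benzyloxy)-4-methoxy-6-pentylbenzoic trifluoroacetic anhydride | CCCCCc1cc(OC)cc(OCc2ccccc2)c1C(=O)OC(=O)C(F)(F)F
F4 | step 6 | benzyl 6-methoxy-2-pentyl-4,6-bis(trimethylsilyloxy)cyclohexa-1,4-diene-1-carboxylate (racemic) | CCCCCC1=C(C(=O)OCc2ccccc2)C(OC)(O[Si](C)(C)C)C=C(O[Si](C)(C)C)C1
F5 | step 6 | benzyl 2-pentyl-4,6-bis(trimethylsilyloxy)benzoate | CCCCCc1cc(O[Si](C)(C)C)cc(O[Si](C)(C)C)c1C(=O)OCc1ccccc1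
F0 | step 5 | none | none
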